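## Retrosynthetic overview

- The target is cut at the C4–C8 bond between the two flavan units, after removal of all benzyl ethers: a C4-(2-ethoxyethoxy) tri-O-benzyl-epiafzelechin (electrophile) and penta-O-benzyl-(+)-catechin (nucleophile, chiral pool).
- The electrophile comes from DDQ oxidation at C4 of tri-O-benzyl-epiafzelechin, which comes from L-Selectride reduction of the (2R)-flavan-3-one, itself made by Baeyer–Villiger oxidation of a (2R)-2-aryl-2H-chromene-3-carbaldehyde.
- The chromene (upper pyran ring, the only ring built) comes from an amine-catalysed oxa-Michael addition followed by a ring-closing intramolecular aldol condensation of a salicylaldehyde with a cinnamaldehyde.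
- Three two-step branches feed the route: phloroglucinol to the salicylaldehyde, 4-hydroxybenzaldehyde to the cinnamaldehyde, (+)-catechin to its pentabenzyl ether.
- Ring order: upper pyran ring closed first, lower flavan taken intact from catechin, the two units joined last.

Assumption: the SMILES defines the target, i.e. a (2R,3R,4R) unit with a 4-hydroxyphenyl group linked 4β→8 to (2R,3S)-catechin (epiafzelechin-(4β→8)-catechin).

## Route

Step 1
Reactants: 1 phloroglucinol
Product: 3 2,4,6-trihydroxybenzaldehyde, via Vilsmeier iminium chloride 2 (not isolated)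
Conditions: POCl3, DMF, EtOAc, 0 °C to rt; then H2O, 60 °C
Reagents that add atoms: N,N-dimethylformamide CN(C)C=O; water O
Why: Vilsmeier–Haack formylation of the very electron-rich ring stops after one substitution because the iminium salt deactivates the ring, and water then hydrolyses it to the aldehyde.

Step 2
Reactants: 3 2,4,6-trihydroxybenzaldehyde
Product: 4 2,4-bis(benzyloxy)-6-hydroxybenzaldehyde
Conditions: BnBr (2.1 equiv), K2CO3, DMF, 0 °C to rt
Reagents that add atoms: benzyl bromide BrCc1ccccc1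
Why: Williamson etherification takes the para OH and one ortho OH, while the remaining ortho OH is held in a hydrogen bond to the formyl group and is the least nucleophilic.

Step 3
Reactants: 5 4-hydroxybenzaldehyde
Product: 6 4-(benzyloxy)benzaldehyde
Conditions: BnBr, K2CO3, acetone, reflux
Reagents that add atoms: benzyl bromide BrCc1ccccc1
Why: Williamson ether synthesis on a single phenol.

Step 4
Reactants: 6 4-(benzyloxy)benzaldehyde
Product: 7 (E)-3-[4-(benzyloxy)phenyl]prop-2-enal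
Conditions: Ph3P=CHCHO (1.1 equiv), toluene, 80 °C
Reagents that add atoms: (triphenylphosphoranylidene)acetaldehyde O=CC=P(c1ccccc1)(c1ccccc1)c1ccccc1
Why: Wittig olefination with a stabilised ylide gives the E-enal, and a slight deficit of ylide limits a second homologation.

Step 5
Reactants: 4 2,4-bis(benzyloxy)-6-hydroxybenzaldehyde; 7 (E)-3-[4-(benzyloxy)phenyl]prop-2-enal
Product: 10 (2R)-5,7-bis(benzyloxy)-2-[4-(benzyloxy)phenyl]-2H-chromene-3-carbaldehyde, via oxa-Michael adduct 8 (not isolated), via aldol adduct 9 (not isolated)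
Conditions: (S)-2-[diphenyl(trimethylsilyloxy)methyl]pyrrolidine (20 mol %), 2-nitrobenzoic acid (20 mol %), toluene, 4 Å MS, rt
Reagents that add atoms: none
Why: In this iminium/enamine cascade the phenol adds to the iminium ion of 7 on the face left open by the CPh2OTMS group (oxa-Michael, sets C2 as R by the usual shielding model; the (R)-catalyst is used if the sense proves opposite), then the enamine closes the pyran ring by intramolecular aldol condensation onto the aryl aldehyde, and loss of water makes it irreversible.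

Step 6
Reactants: 10 (2R)-5,7-bis(benzyloxy)-2-[4-(benzyloxy)phenyl]-2H-chromene-3-carbaldehyde
Product: 12 (2R)-5,7-bis(benzyloxy)-2-[4-(benzyloxy)phenyl]chroman-3-one, via enol formate 11 (not isolated)
Conditions: mCPBA (1.1 equiv), CH2Cl2/pH 7.5 phosphate buffer, 0 °C; then KHCO3 (cat.), MeOH, 0 °C
Reagents that add atoms: 3-chloroperoxybenzoic acid OOC(=O)c1cccc(Cl)c1
Why: Baeyer–Villiger oxidation of an α-substituted cinnamaldehyde makes the electron-rich alkenyl group migrate to give the enol formate, and mild methanolysis then releases the C3 ketone without touching C2.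

Step 7
Reactants: 12 (2R)-5,7-bis(benzyloxy)-2-[4-(benzyloxy)phenyl]chroman-3-one
Product: 13 (2R,3R)-5,7-bis(benzyloxy)-2-[4-(benzyloxy)phenyl]chroman-3-ol
Conditions: L-Selectride, LiBr, THF, −78 °C; then H2O
Reagents that add atoms: none
Why: Substrate-controlled ketone reduction in which the bulky hydride attacks anti to the C2 aryl group, giving the 2,3-cis alcohol (3R) as in the known catechin-to-epicatechin inversion.

Step 8
Reactants: 13 (2R,3R)-5,7-bis(benzyloxy)-2-[4-(benzyloxy)phenyl]chroman-3-ol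
Product: 14 (2R,3R,4S)-5,7-bis(benzyloxy)-2-[4-(benzyloxy)phenyl]-4-(2-ethoxyethoxy)chroman-3-ol
Conditions: DDQ (2 equiv), 2-ethoxyethanol, CH2Cl2, rt
Reagents that add atoms: 2-ethoxyethanol CCOCCO
Why: DDQ benzylic oxidation abstracts hydride from C4 (cation stabilised by the 5,7-dialkoxy ring) and the alcohol traps it trans to the C3 hydroxyl, giving the 4β ether.

Step 9
Reactants: 15 (+)-catechin
Product: 16 5,7,3',4'-tetra-O-benzyl-(+)-catechin
Conditions: BnBr (4.2 equiv), K2CO3, DMF, 0 °C to rt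
Reagents that add atoms: benzyl bromide BrCc1ccccc1
Why: Williamson etherification under mild carbonate conditions takes only the four phenols and leaves C2 and C3 of the chiral-pool unit untouched.

Step 10
Reactants: 16 5,7,3',4'-tetra-O-benzyl-(+)-catechin
Product: 17 3,5,7,3',4'-penta-O-benzyl-(+)-catechin
Conditions: NaH, BnBr, DMF, 0 °C to rt
Reagents that add atoms: benzyl bromide BrCc1ccccc1
Why: Williamson etherification of the secondary alcohol, safe now that no free phenol can open the ring, gives a nucleophile with no hydroxyl to be O-alkylated or silylated in the coupling.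

Step 11
Reactants: 14 (2R,3R,4S)-5,7-bis(benzyloxy)-2-[4-(benzyloxy)phenyl]-4-(2-ethoxyethoxy)chroman-3-ol; 17 3,5,7,3',4'-penta-O-benzyl-(+)-catechin (3 equiv)
Product: 18 octa-O-benzyl epiafzelechin-(4β→8)-catechin
Conditions: TMSOTf (0.2 equiv), CH2Cl2, −78 °C; then aq. NaHCO3
Reagents that add atoms: none
Why: Lewis-acid SN1 Friedel–Crafts alkylation in which C8 of 17 attacks the flavan-4-yl cation from the β-face, anti to the C3 hydroxyl, setting C4 as R (3,4-trans), while the excess of 17 suppresses oligomers.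

Step 12
Reactants: 18 octa-O-benzyl epiafzelechin-(4β→8)-catechin
Product: 19 epiafzelechin-(4β→8)-catechin (gambiriin C as defined by the SMILES)
Conditions: H2 (1 atm), 20% Pd(OH)2/C, THF/MeOH/H2O, rt
Reagents that add atoms: none
Why: Hydrogenolysis removes all eight benzyl ethers under Pearlman conditions that leave the C2–O and C4–C8 benzylic bonds intact.

## Compound list

1 | phloroglucinol (benzene-1,3,5-triol) | Oc1cc(O)cc(O)c1 | starting material
2 | [(2,4,6-trihydroxyphenyl)methylidene]dimethyliminium chloride | C[N+](C)=Cc1c(O)cc(O)cc1O.[Cl-] | intermediate (not isolated)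
3 | 2,4,6-trihydroxybenzaldehyde | O=Cc1c(O)cc(O)cc1O | intermediate
4 | 2,4-bis(benzyloxy)-6-hydroxybenzaldehyde | O=Cc1c(O)cc(OCc2ccccc2)cc1OCc1ccccc1 | intermediate
5 | 4-hydroxybenzaldehyde | O=Cc1ccc(O)cc1 | starting material
6 | 4-(benzyloxy)benzaldehyde | O=Cc1ccc(OCc2ccccc2)cc1 | intermediate
7 | (E)-3-[4-(benzyloxy)phenyl]prop-2-enal | O=C/C=C/c1ccc(OCc2ccccc2)cc1 | intermediate
8 | (3S)-3-[3,5-bis(benzyloxy)-2-formylphenoxy]-3-[4-(benzyloxy)phenyl]propanal (oxa-Michael adduct, carried as the catalyst enamine; same spatial arrangement as C2 of 10) | O=CC[C@H](Oc1cc(OCc2ccccc2)cc(OCc2ccccc2)c1C=O)c1ccc(OCc2ccccc2)cc1 | intermediate (not isolated)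
9 | (2S)-5,7-bis(benzyloxy)-2-[4-(benzyloxy)phenyl]-4-hydroxychromane-3-carbaldehyde (aldol adduct, C3/C4 mixture, carried as the catalyst iminium; same spatial arrangement at C2 as 10) | O=CC1C(O)c2c(OCc3ccccc3)cc(OCc3ccccc3)cc2O[C@@H]1c1ccc(OCc2ccccc2)cc1 | intermediate (not isolated)
10 | (2R)-5,7-bis(benzyloxy)-2-[4-(benzyloxy)phenyl]-2H-chromene-3-carbaldehyde | O=CC1=Cc2c(OCc3ccccc3)cc(OCc3ccccc3)cc2O[C@@H]1c1ccc(OCc2ccccc2)cc1 | intermediate
11 | (2R)-5,7-bis(benzyloxy)-2-[4-(benzyloxy)phenyl]-2H-chromen-3-yl formate | O=COC1=Cc2c(OCc3ccccc3)cc(OCc3ccccc3)cc2O[C@@H]1c1ccc(OCc2ccccc2)cc1 | intermediate (not isolated)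
12 | (2R)-5,7-bis(benzyloxy)-2-[4-(benzyloxy)phenyl]chroman-3-one | O=C1Cc2c(OCc3ccccc3)cc(OCc3ccccc3)cc2O[C@@H]1c1ccc(OCc2ccccc2)cc1 | intermediate
13 | (2R,3R)-5,7-bis(benzyloxy)-2-[4-(benzyloxy)phenyl]chroman-3-ol (5,7,4'-tri-O-benzyl-epiafzelechin) | O[C@@H]1Cc2c(OCc3ccccc3)cc(OCc3ccccc3)cc2O[C@@H]1c1ccc(OCc2ccccc2)cc1 | intermediate
14 | (2R,3R,4S)-5,7-bis(benzyloxy)-2-[4-(benzyloxy)phenyl]-4-(2-ethoxyethoxy)chroman-3-ol | c1ccccc1COc1ccc([C@H]2Oc3cc(OCc4ccccc4)cc(OCc4ccccc4)c3[C@H](OCCOCC)[C@H]2O)cc1 | intermediate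
15 | (+)-catechin, (2R,3S)-2-(3,4-dihydroxyphenyl)chromane-3,5,7-triol | O[C@H]1Cc2c(O)cc(O)cc2O[C@@H]1c1ccc(O)c(O)c1 | starting material
16 | 5,7,3',4'-tetra-O-benzyl-(+)-catechin, (2R,3S)-5,7-bis(benzyloxy)-2-[3,4-bis(benzyloxy)phenyl]chroman-3-ol | O[C@H]1Cc2c(OCc3ccccc3)cc(OCc3ccccc3)cc2O[C@@H]1c1ccc(OCc2ccccc2)c(OCc2ccccc2)c1 | intermediate
17 | 3,5,7,3',4'-penta-O-benzyl-(+)-catechin, (2R,3S)-3,5,7-tris(benzyloxy)-2-[3,4-bis(benzyloxy)phenyl]chromane | C(c1ccccc1)O[C@H]1Cc2c(OCc3ccccc3)cc(OCc3ccccc3)cc2O[C@@H]1c1ccc(OCc2ccccc2)c(OCc2ccccc2)c1 | intermediate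
18 | (2R,3R,4R)-5,7-bis(benzyloxy)-2-[4-(benzyloxy)phenyl]-4-[(2R,3S)-3,5,7-tris(benzyloxy)-2-[3,4-bis(benzyloxy)phenyl]chroman-8-yl]chroman-3-ol | c1ccccc1COc1ccc([C@H]2Oc3cc(OCc4ccccc4)cc(OCc4ccccc4)c3[C@H](c3c(OCc4ccccc4)cc(OCc4ccccc4)c4c3O[C@H](c3ccc(OCc5ccccc5)c(OCc5ccccc5)c3)[C@@H](OCc3ccccc3)C4)[C@H]2O)cc1 | intermediate
19 | (2R,3R,4R)-2-(4-hydroxyphenyl)-4-[(2R,3S)-2-(3,4-dihydroxyphenyl)-3,5,7-trihydroxychroman-8-yl]chromane-3,5,7-triol | Oc1ccc([C@H]2Oc3cc(O)cc(O)c3[C@H](c3c(O)cc(O)c4c3O[C@H](c3ccc(O)c(O)c3)[C@@H](O)C4)[C@H]2O)cc1 | target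

## Step count

Total steps: 12. Longest linear sequence: 8 (steps 1, 2, 5, 6, 7, 8, 11, 12; the branch through steps 3 and 4 is equally long), which is two thirds of the total.

## Steps most likely to fail, with fallbacks

**Step 5 (organocatalytic oxa-Michael/aldol).** The aldehyde of 4 is hindered and electron-rich and enal 7 is a weak iminium acceptor, so conversion or ee may be poor. The fallback sets out from 4 and 7 and gives up catalyst control for a racemic ring synthesis plus classical resolution. K2CO3 in dioxane at 80 °C gives the racemic 2H-chromene-3-carbaldehyde F1. The conditions of step 6 take it through the racemic enol formate F2 to the racemic flavan-3-one F3, and the conditions of step 7 give the racemic cis-flavan-3-ol F4. Esterification with (S)-O-methylmandelic acid (DCC, DMAP) gives the ester of the (2R,3R)-alcohol F5 and the ester of the (2S,3S)-alcohol F6, which are separated on silica. Methanolysis of F5 (K2CO3, MeOH) returns the route at 13.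

**Step 6 (Baeyer–Villiger).** The peracid may epoxidise the alkene, oxidise the trialkoxy ring, or give the acid by hydride migration. The fallback sets out from 10 and replaces the oxygen insertion by a Curtius degradation. Pinnick oxidation (NaClO2, NaH2PO4, 2-methyl-2-butene, t-BuOH/H2O) gives the chromene-3-carboxylic acid F7. DPPA and Et3N in toluene convert it into the acyl azide F8, which rearranges at 80 °C to the vinyl isocyanate F9; neither is isolated. Cold dilute HCl in THF hydrolyses F9, and the route is rejoined at ketone 12.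

**Step 11 (interflavan coupling).** The electrophile 14 carries its own nucleophilic C8 and C6, so self-condensation and higher oligomers can compete even with excess 17. The fallback sets out from 14 and blocks that position. NBS in CH2Cl2 at −78 °C gives the 8-bromo electrophile F10. TMSOTf-promoted coupling with 17 gives the 8-bromo octabenzyl dimer F11. Hydrogenolysis over Pd(OH)2/C with Et3N present removes the bromine together with the benzyl groups and comes back to the route at 19.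

## Further compounds

F1 | step 5 | racemic 5,7-bis(benzyloxy)-2-[4-(benzyloxy)phenyl]-2H-chromene-3-carbaldehyde | O=CC1=Cc2c(OCc3ccccc3)cc(OCc3ccccc3)cc2OC1c1ccc(OCc2ccccc2)cc1
F2 | step 5 | racemic 5,7-bis(benzyloxy)-2-[4-(benzyloxy)phenyl]-2H-chromen-3-yl formate | O=COC1=Cc2c(OCc3ccccc3)cc(OCc3ccccc3)cc2OC1c1ccc(OCc2ccccc2)cc1
F3 | step 5 | racemic 5,7-bis(benzyloxy)-2-[4-(benzyloxy)phenyl]chroman-3-one | O=C1Cc2c(OCc3ccccc3)cc(OCc3ccccc3)cc2OC1c1ccc(OCc2ccccc2)cc1
F4 | step 5 | racemic cis-5,7-bis(benzyloxy)-2-[4-(benzyloxy)phenyl]chroman-3-ol (2R*,3R*; one enantiomer drawn) | O[C@@H]1Cc2c(OCc3ccccc3)cc(OCc3ccccc3)cc2O[C@@H]1c1ccc(OCc2ccccc2)cc1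
F5 | step 5 | (2R,3R)-5,7-bis(benzyloxy)-2-[4-(benzyloxy)phenyl]chroman-3-yl (S)-2-methoxy-2-phenylacetate | CO[C@H](C(=O)O[C@@H]1Cc2c(OCc3ccccc3)cc(OCc3ccccc3)cc2O[C@@H]1c1ccc(OCc2ccccc2)cc1)c1ccccc1
F6 | step 5 | (2S,3S)-5,7-bis(benzyloxy)-2-[4-(benzyloxy)phenyl]chroman-3-yl (S)-2-methoxy-2-phenylacetate | CO[C@H](C(=O)O[C@H]1Cc2c(OCc3ccccc3)cc(OCc3ccccc3)cc2O[C@H]1c1ccc(OCc2ccccc2)cc1)c1ccccc1
F7 | step 6 | (2R)-5,7-bis(benzyloxy)-2-[4-(benzyloxy)phenyl]-2H-chromene-3-carboxylic acid | OC(=O)C1=Cc2c(OCc3ccccc3)cc(OCc3ccccc3)cc2O[C@@H]1c1ccc(OCc2ccccc2)cc1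
F8 | step 6 | (2R)-5,7-bis(benzyloxy)-2-[4-(benzyloxy)phenyl]-2H-chromene-3-carbonyl azide | [N-]=[N+]=NC(=O)C1=Cc2c(OCc3ccccc3)cc(OCc3ccccc3)cc2O[C@@H]1c1ccc(OCc2ccccc2)cc1
F9 | step 6 | (2R)-5,7-bis(benzyloxy)-2-[4-(benzyloxy)phenyl]-3-isocyanato-2H-chromene | O=C=NC1=Cc2c(OCc3ccccc3)cc(OCc3ccccc3)cc2O[C@@H]1c1ccc(OCc2ccccc2)cc1
F10 | step 11 | (2R,3R,4S)-8-bromo-5,7-bis(benzyloxy)-2-[4-(benzyloxy)phenyl]-4-(2-ethoxyethoxy)chroman-3-ol | c1ccccc1COc1ccc([C@H]2Oc3c(Br)c(OCc4ccccc4)cc(OCc4ccccc4)c3[C@H](OCCOCC)[C@H]2O)cc1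
F11 | step 11 | 8-bromo derivative of 18 (bromine on C8 of the upper unit) | c1ccccc1COc1ccc([C@H]2Oc3c(Br)c(OCc4ccccc4)cc(OCc4ccccc4)c3[C@H](c3c(OCc4ccccc4)cc(OCc4ccccc4)c4c3O[C@H](c3ccc(OCc5ccccc5)c(OCc5ccccc5)c3)[C@@H](OCc3ccccc3)C4)[C@H]2O)cc1
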